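**Retrosynthetic overview**
- Target 16 ← removal of three MOM ethers from (3R)-ketone 15 ← oxidation of cis-(3R,4R)-alcohol 14 ← asymmetric transfer hydrogenation with dynamic kinetic resolution of racemic isoflavanone 13, where C3 is set.
- 13 ← ring C made in one operation from aryl ester 9: iodine–lithium exchange, 1,3 O→C acyl shift (C4–C4a bond), then 6-endo oxa-Michael closure (O1–C2 bond).
- Enabling feature: in ring C the ether oxygen O1 (on C8a) and the ketone carbon C4 (on C4a) sit on neighbouring carbons of ring A and are bridged by C2–C3. Ring C is therefore a 2-acylphenol joined to a 2-arylacrylic unit: O1 can first hold C2–C3–C4 as an acrylate ester, and an iodine at C4a (para to the 7-oxygen) marks where the acyl group lands.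
- 9 ← esterification of ring-B 2-arylacrylic acid 6 (from acetophenone 1: MOM protection, C5 bromination, Stille prenylation, enol triflate, hydroxycarbonylation) with ring-A iodophenol 8 (from phenol 7).
- Rings A and B are bought as arenes; ring C is the only ring formed (step 8).

Key step: step 8

Remark: isoflavanone numbering is used (ring C: O1, C2, C3, C4; ring A: C4a–C8a; ring B primed); the target SMILES corresponds to the (3R) enantiomer; compounds 1 and 7 are taken as catalogue chemicals.

**Step 1**
Reactants: 1 1-(2,3-dihydroxy-4-methoxyphenyl)ethan-1-one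
Product: 2 1-[4-methoxy-2,3-bis(methoxymethoxy)phenyl]ethan-1-one
Conditions: NaH (2.3 equiv), MOMCl (2.4 equiv), DMF, 0 °C → 20 °C
Reagents that add atoms: chloromethyl methyl ether (MOMCl), COCCl
Why: O-alkylation of both sodium phenoxides with MOMCl (acetal-type Williamson etherification), NaH being used because the 2-OH is hydrogen-bonded to the ketone and reacts sluggishly with amine bases.

**Step 2**
Reactants: 2 bis-MOM acetophenone
Product: 3 1-[5-bromo-4-methoxy-2,3-bis(methoxymethoxy)phenyl]ethan-1-one
Conditions: NBS (1.05 equiv), MeCN, 0 °C → 20 °C, dark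
Reagents that add atoms: N-bromosuccinimide, O=C1CCC(=O)N1Br
Why: Electrophilic aromatic bromination should go to C5, the only free position that is ortho to the methoxy group, para to the 2-oxygen and meta to the acetyl group, whereas C6 is deactivated by the adjacent acetyl group.

**Step 3**
Reactants: 3 aryl bromide
Product: 4 1-[4-methoxy-2,3-bis(methoxymethoxy)-5-(3-methylbut-2-en-1-yl)phenyl]ethan-1-one
Conditions: tributyl(3-methylbut-2-en-1-yl)stannane (1.3 equiv), Pd(PPh3)4 (5 mol %), DMF, 100 °C
Reagents that add atoms: tributyl(3-methylbut-2-en-1-yl)stannane, CCCC[Sn](CCCC)(CCCC)CC=C(C)C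
Why: Stille cross-coupling of the aryl bromide with the prenylstannane, which with Pd(PPh3)4 should transfer the allyl unit at its tin-bearing carbon to give the linear prenyl arene while ketone and MOM ethers stay inert.

**Step 4**
Reactants: 4 prenylated aryl methyl ketone
Product: 5 1-[4-methoxy-2,3-bis(methoxymethoxy)-5-(3-methylbut-2-en-1-yl)phenyl]ethenyl trifluoromethanesulfonate
Conditions: KN(SiMe3)2 (1.1 equiv), THF, −78 °C; PhNTf2 (1.1 equiv), −78 → 0 °C; purified on base-washed silica and used promptly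
Reagents that add atoms: N-phenylbis(trifluoromethanesulfonimide), O=S(=O)(N(c1ccccc1)S(=O)(=O)C(F)(F)F)C(F)(F)F
Why: Enol triflate formation by kinetic deprotonation of the methyl ketone and O-sulfonylation of the potassium enolate, the only acidic site under these conditions.

**Step 5**
Reactants: 5 enol triflate
Product: 6 2-[4-methoxy-2,3-bis(methoxymethoxy)-5-(3-methylbut-2-en-1-yl)phenyl]prop-2-enoic acid
Conditions: Pd(OAc)2 (5 mol %), dppp (6 mol %), CO (1 atm), KOAc (3 equiv), DMF/H2O (10:1), 50 °C; citric acid work-up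
Reagents that add atoms: carbon monoxide, [C-]#[O+]; water, O
Why: Palladium-catalysed hydroxycarbonylation of an enol triflate (oxidative addition, CO insertion, capture of the acylpalladium by acetate/water) puts the carboxyl group on the arene-bearing carbon without regiochemical ambiguity.

**Step 6**
Reactants: 7 3-(methoxymethoxy)phenol
Product: 8 2-iodo-5-(methoxymethoxy)phenol
Conditions: I2 (1.0 equiv), NaHCO3 (1.1 equiv), THF/H2O (1:1), 0 → 20 °C
Reagents that add atoms: iodine, II
Why: Electrophilic iodination of the phenoxide, which for 3-alkoxyphenols under these conditions is known to favour the position ortho to the phenoxide oxygen and para to the alkoxy group; the 4-iodo isomer would be removed by chromatography.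

**Step 7**
Reactants: 6 2-arylacrylic acid; 8 2-iodo-5-(methoxymethoxy)phenol
Product: 9 2-iodo-5-(methoxymethoxy)phenyl 2-[4-methoxy-2,3-bis(methoxymethoxy)-5-(3-methylbut-2-en-1-yl)phenyl]prop-2-enoate
Conditions: EDC·HCl (1.3 equiv), DMAP (0.2 equiv), CH2Cl2, 0 → 20 °C
Reagents that add atoms: none
Why: Steglich esterification (carbodiimide activation, DMAP acyl transfer) joins the two halves under neutral conditions that spare the MOM acetals, the aryl iodide and the acrylate.

**Step 8**
Reactants: 9 2-iodoaryl 2-arylacrylate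
Product: 13 racemic 7-(methoxymethoxy)-3-[4-methoxy-2,3-bis(methoxymethoxy)-5-(3-methylbut-2-en-1-yl)phenyl]chroman-4-one, via ortho-lithiated aryl acrylate 10 (not isolated), via lithium 2-acylphenoxide 11 (not isolated), via lithium enolate 12 (not isolated)
Conditions: n-BuLi (1.05 equiv), THF/Et2O (4:1), −100 °C, 15 min; then MeOH (5 equiv), −78 → 20 °C; aq. NH4Cl
Reagents that add atoms: none
Why: Proposed new method: iodine–lithium exchange at −100 °C should outrun addition of n-BuLi to the ester or the acrylate, and the ortho-lithiated ester 10 then passes the acryloyl group from O to C through a four-membered alkoxide (1,3 O→C acyl shift, anionic Fries type), which forms the C4–C4a bond and frees phenoxide 11. The closest known reactions are the halogen–lithium-exchange-induced anionic Fries rearrangement of 2-iodophenyl benzoates and the fluoride-induced insertion of arynes into the C–O bond of acrylic acids, which passes through the same ortho-metalated aryl acrylate and ends in chroman-4-ones; new here is a 2-arylacrylate under organolithium conditions. Ring C closes when, once MeOH is added, the phenoxide oxygen of 11 adds to the terminal CH2 of the 2-aryl enone in a 6-endo-trig oxa-Michael reaction (O1–C2 bond), the mode by which 2'-hydroxy-α-methylenedeoxybenzoins are known to give isoflavanones. The C3 stereocentre arises by uncontrolled protonation of enolate 12, so 13 is racemic by design and C3 is set in step 9. The selectivities needed are the site of acylation, fixed at C4a by the iodine (ortho to the ester oxygen, para to the 7-oxygen), and 1,3-acyl transfer over 6-endo attack of the carbanion on the acrylate CH2, secured by the Z conformation of the aryl ester, which holds the carbonyl carbon beside the carbanion and the CH2 group out of reach.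

**Step 9**
Reactants: 13 racemic isoflavanone
Product: 14 (3R,4R)-7-(methoxymethoxy)-3-[4-methoxy-2,3-bis(methoxymethoxy)-5-(3-methylbut-2-en-1-yl)phenyl]chroman-4-ol (cis)
Conditions: RuCl(p-cymene)[(R,R)-TsDPEN] (2 mol %), HCO2H/Et3N (5:2), EtOAc, 40 °C
Reagents that add atoms: none
Why: Noyori–Ikariya asymmetric transfer hydrogenation with dynamic kinetic resolution, as known for isoflavanones: Et3N equilibrates C3 through the enol while the (R,R)-catalyst should reduce the (3R)-ketone from the face anti to the aryl group, giving 4R (the sense known for chroman-4-one) and hence the cis-(3R,4R)-alcohol, with the prenyl alkene untouched.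

**Step 10**
Reactants: 14 cis-(3R,4R)-isoflavan-4-ol
Product: 15 (3R)-7-(methoxymethoxy)-3-[4-methoxy-2,3-bis(methoxymethoxy)-5-(3-methylbut-2-en-1-yl)phenyl]chroman-4-one
Conditions: Dess–Martin periodinane (1.3 equiv), CH2Cl2, 0 → 20 °C; pH 7 buffer/Na2S2O3 work-up
Reagents that add atoms: none
Why: Dess–Martin oxidation of the benzylic secondary alcohol removes the C4 stereocentre under base-free conditions, so the C3 configuration set in step 9 should be kept.

**Step 11**
Reactants: 15 (3R)-tris-MOM isoflavanone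
Product: 16 (3R)-3-[2,3-dihydroxy-4-methoxy-5-(3-methylbut-2-en-1-yl)phenyl]-7-hydroxychroman-4-one
Conditions: ZnBr2 (3 equiv), n-PrSH (6 equiv), CH2Cl2, 0 °C, about 10 min; pH 7 buffer work-up
Reagents that add atoms: none
Why: Lewis-acid/thiol cleavage of the three MOM acetals (ZnBr2 activates the acetal oxygen, the thiol traps the methoxymethyl cation) is fast, aprotic and cold, so neither enolization at C3 nor protonation of the prenyl double bond is expected.

**Compound list**
1 | 1-(2,3-dihydroxy-4-methoxyphenyl)ethan-1-one | CC(=O)c1ccc(OC)c(O)c1O | starting material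
2 | 1-[4-methoxy-2,3-bis(methoxymethoxy)phenyl]ethan-1-one | CC(=O)c1ccc(OC)c(OCOC)c1OCOC | intermediate
3 | 1-[5-bromo-4-methoxy-2,3-bis(methoxymethoxy)phenyl]ethan-1-one | CC(=O)c1cc(Br)c(OC)c(OCOC)c1OCOC | intermediate
4 | 1-[4-methoxy-2,3-bis(methoxymethoxy)-5-(3-methylbut-2-en-1-yl)phenyl]ethan-1-one | CC(=O)c1cc(CC=C(C)C)c(OC)c(OCOC)c1OCOC | intermediate
5 | 1-[4-methoxy-2,3-bis(methoxymethoxy)-5-(3-methylbut-2-en-1-yl)phenyl]ethenyl trifluoromethanesulfonate | C=C(OS(=O)(=O)C(F)(F)F)c1cc(CC=C(C)C)c(OC)c(OCOC)c1OCOC | intermediate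
6 | 2-[4-methoxy-2,3-bis(methoxymethoxy)-5-(3-methylbut-2-en-1-yl)phenyl]prop-2-enoic acid | C=C(C(=O)O)c1cc(CC=C(C)C)c(OC)c(OCOC)c1OCOC | intermediate
7 | 3-(methoxymethoxy)phenol | COCOc1cccc(O)c1 | starting material
8 | 2-iodo-5-(methoxymethoxy)phenol | COCOc1ccc(I)c(O)c1 | intermediate
9 | 2-iodo-5-(methoxymethoxy)phenyl 2-[4-methoxy-2,3-bis(methoxymethoxy)-5-(3-methylbut-2-en-1-yl)phenyl]prop-2-enoate | C=C(C(=O)Oc1cc(OCOC)ccc1I)c1cc(CC=C(C)C)c(OC)c(OCOC)c1OCOC | intermediate
10 | 2-lithio-5-(methoxymethoxy)phenyl 2-arylprop-2-enoate (aryl as in 6) | C=C(C(=O)Oc1cc(OCOC)ccc1[Li])c1cc(CC=C(C)C)c(OC)c(OCOC)c1OCOC | intermediate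
11 | lithium 5-(methoxymethoxy)-2-(2-arylprop-2-enoyl)phenoxide (aryl as in 6) | [Li+].[O-]c1cc(OCOC)ccc1C(=O)C(=C)c1cc(CC=C(C)C)c(OC)c(OCOC)c1OCOC | intermediate
12 | lithium 3-aryl-7-(methoxymethoxy)-2H-chromen-4-olate (aryl as in 6) | [Li+].[O-]C1=C(c2cc(CC=C(C)C)c(OC)c(OCOC)c2OCOC)COc2cc(OCOC)ccc21 | intermediate
13 | racemic 7-(methoxymethoxy)-3-[4-methoxy-2,3-bis(methoxymethoxy)-5-(3-methylbut-2-en-1-yl)phenyl]chroman-4-one | COc1c(CC=C(C)C)cc(C2COc3cc(OCOC)ccc3C2=O)c(OCOC)c1OCOC | intermediate
14 | (3R,4R)-7-(methoxymethoxy)-3-[4-methoxy-2,3-bis(methoxymethoxy)-5-(3-methylbut-2-en-1-yl)phenyl]chroman-4-ol | COc1c(CC=C(C)C)cc([C@@H]2COc3cc(OCOC)ccc3[C@@H]2O)c(OCOC)c1OCOC | intermediate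
15 | (3R)-7-(methoxymethoxy)-3-[4-methoxy-2,3-bis(methoxymethoxy)-5-(3-methylbut-2-en-1-yl)phenyl]chroman-4-one | COc1c(CC=C(C)C)cc([C@@H]2COc3cc(OCOC)ccc3C2=O)c(OCOC)c1OCOC | intermediate
16 | (3R)-3-[2,3-dihydroxy-4-methoxy-5-(3-methylbut-2-en-1-yl)phenyl]-7-hydroxychroman-4-one | COc1c(CC=C(C)C)cc([C@@H]2COc3cc(O)ccc3C2=O)c(O)c1O | target

**Step count**
Total steps: 11. Longest linear sequence: 10 steps (steps 1–5, then 7–11).

**Steps most likely to fail**

Step 8. What may go wrong: n-BuLi adds to the acrylate or the ester carbonyl before the iodine–lithium exchange, or the lithiated ring attacks the acrylate CH2 (6-endo) and gives a 3-aryl-dihydrocoumarin instead of migrating the acyl group. The fallback uses known reactions in separate stages, sets out from 8 and 6 and returns at 13. Phenol 8 is silylated (TBSCl, imidazole, DMF) to tert-butyl[2-iodo-5-(methoxymethoxy)phenoxy]dimethylsilane F1. F1 is stannylated ((Bu3Sn)2, Pd(PPh3)4, toluene, 110 °C) to tert-butyl[5-(methoxymethoxy)-2-(tributylstannyl)phenoxy]dimethylsilane F2. Acid 6 is converted with 1-chloro-N,N,2-trimethylprop-1-en-1-amine (CH2Cl2, 0 °C) into 2-[4-methoxy-2,3-bis(methoxymethoxy)-5-(3-methylbut-2-en-1-yl)phenyl]prop-2-enoyl chloride F3. Stille acylation of F3 with F2 (PdCl2(PPh3)2, toluene, 80 °C) gives 1-[2-(tert-butyldimethylsilyloxy)-4-(methoxymethoxy)phenyl]-2-[4-methoxy-2,3-bis(methoxymethoxy)-5-(3-methylbut-2-en-1-yl)phenyl]prop-2-en-1-one F4. Bu4NF/AcOH (THF, 0 °C) then removes the silyl group and the freed phenol closes ring C by 6-endo oxa-Michael addition to give 13.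

Step 9. What may go wrong: enolization of 13 is slower than hydride transfer, so the resolution stops being dynamic, or the ortho-substituted aryl group erodes the cis facial selectivity. The fallback sets out from 13 and returns at 15. Racemic 13 is separated by preparative chromatography on a chiral stationary phase; the (3R) enantiomer is 15. The unwanted (3S)-7-(methoxymethoxy)-3-[4-methoxy-2,3-bis(methoxymethoxy)-5-(3-methylbut-2-en-1-yl)phenyl]chroman-4-one F5 is racemized with Et3N in toluene and resubmitted.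

Step 11. What may go wrong: partial loss of configuration at C3 through Lewis-acid-promoted enolization, thioketal formation at C4, or addition to the prenyl double bond during acetal cleavage. The fallback moves the acetal cleavage to the racemic stage and makes the last step a buffered desilylation; it sets out from 13 and returns at 16. HCl/MeOH (40 °C) converts 13 into racemic 3-[2,3-dihydroxy-4-methoxy-5-(3-methylbut-2-en-1-yl)phenyl]-7-hydroxychroman-4-one F6. TBSCl/imidazole (DMF) gives the racemic tris(tert-butyldimethylsilyl) ether F7. The conditions of step 9 should give the cis-(3R,4R)-tris-silyl isoflavan-4-ol F8. Dess–Martin oxidation gives the (3R)-tris-silyl isoflavanone F9, and HF·pyridine (THF/pyridine, 0 °C) frees 16.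

**Further compounds**
F1 | step 8 | tert-butyl[2-iodo-5-(methoxymethoxy)phenoxy]dimethylsilane | COCOc1ccc(I)c(O[Si](C)(C)C(C)(C)C)c1
F2 | step 8 | tert-butyl[5-(methoxymethoxy)-2-(tributylstannyl)phenoxy]dimethylsilane | CCCC[Sn](CCCC)(CCCC)c1ccc(OCOC)cc1O[Si](C)(C)C(C)(C)C
F3 | step 8 | 2-[4-methoxy-2,3-bis(methoxymethoxy)-5-(3-methylbut-2-en-1-yl)phenyl]prop-2-enoyl chloride | C=C(C(=O)Cl)c1cc(CC=C(C)C)c(OC)c(OCOC)c1OCOC
F4 | step 8 | 1-[2-(tert-butyldimethylsilyloxy)-4-(methoxymethoxy)phenyl]-2-[4-methoxy-2,3-bis(methoxymethoxy)-5-(3-methylbut-2-en-1-yl)phenyl]prop-2-en-1-one | C=C(C(=O)c1ccc(OCOC)cc1O[Si](C)(C)C(C)(C)C)c1cc(CC=C(C)C)c(OC)c(OCOC)c1OCOC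
F5 | step 9 | (3S)-7-(methoxymethoxy)-3-[4-methoxy-2,3-bis(methoxymethoxy)-5-(3-methylbut-2-en-1-yl)phenyl]chroman-4-one | COc1c(CC=C(C)C)cc([C@H]2COc3cc(OCOC)ccc3C2=O)c(OCOC)c1OCOC
F6 | step 11 | racemic 3-[2,3-dihydroxy-4-methoxy-5-(3-methylbut-2-en-1-yl)phenyl]-7-hydroxychroman-4-one | COc1c(CC=C(C)C)cc(C2COc3cc(O)ccc3C2=O)c(O)c1O
F7 | step 11 | racemic 7-(tert-butyldimethylsilyloxy)-3-[2,3-bis(tert-butyldimethylsilyloxy)-4-methoxy-5-(3-methylbut-2-en-1-yl)phenyl]chroman-4-one | COc1c(CC=C(C)C)cc(C2COc3cc(O[Si](C)(C)C(C)(C)C)ccc3C2=O)c(O[Si](C)(C)C(C)(C)C)c1O[Si](C)(C)C(C)(C)C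
F8 | step 11 | (3R,4R)-7-(tert-butyldimethylsilyloxy)-3-[2,3-bis(tert-butyldimethylsilyloxy)-4-methoxy-5-(3-methylbut-2-en-1-yl)phenyl]chroman-4-ol | COc1c(CC=C(C)C)cc([C@@H]2COc3cc(O[Si](C)(C)C(C)(C)C)ccc3[C@@H]2O)c(O[Si](C)(C)C(C)(C)C)c1O[Si](C)(C)C(C)(C)C
F9 | step 11 | (3R)-7-(tert-butyldimethylsilyloxy)-3-[2,3-bis(tert-butyldimethylsilyloxy)-4-methoxy-5-(3-methylbut-2-en-1-yl)phenyl]chroman-4-one | COc1c(CC=C(C)C)cc([C@@H]2COc3cc(O[Si](C)(C)C(C)(C)C)ccc3C2=O)c(O[Si](C)(C)C(C)(C)C)c1O[Si](C)(C)C(C)(C)C
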